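**Plan**

1. Retrosynthesis: (1) the four O‑benzyl bonds and a benzylic C=O (a temporary oxidation level) lead back to hydroxy ketone 21. (2) The C2–C(benzylic) bond and the C3–O bond, on adjacent carbons of ring B, are cut together to give 2,3‑naphthalyne 20 and benzoic acid 19. (3) The C1–aryl bond is cut to bromonaphthol 7 and boronate 10. (4) Ring B is cut at C1–C8a and C4–C4a into a ring A aryne and an oxygenated diene.
2. Enabling feature: C2 (carbon substituent) and C3 (oxygen) are neighbours on ring B, and the C1 aryl group is the only substituent beside this edge. An aryne at C2–C3 takes exactly this carbon/oxygen pair from a carboxylic acid, and the C1 aryl group sends the oxygen to C3.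
3. Forward order: ring A comes from phenol 1, and ring B is annulated by an aryne Diels–Alder reaction (step 2). The C2 hydroxyl so obtained is a temporary handle: it directs bromination and arylation to C1, lithiation and silylation to C3, and then leaves as triflate. The catechol ring is joined in step 10, and the carbonyl helper and the benzyl groups are removed in steps 11 and 12.
4. Stereochemistry: the target has no stereocentre, so none is set; the transient stereocentre of 5 is destroyed by aromatisation.

Key step: step 10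

Remark: the C1–aryl axis is not defined in the target and is treated as racemic or freely rotating. Naphthalene locants follow the target throughout (C1 aryl, C2 benzyl, C3 hydroxyl, C5/C7 methoxy, C6 oxygen).

**Step 1**
Reactants: 1 4-bromo-2,6-dimethoxyphenol
Product: 2 aryl bromide 2-(benzyloxy)-5-bromo-1,3-dimethoxybenzene
Conditions: BnBr, K2CO3, DMF, 60 °C
Reagents that add atoms: benzyl bromide, BrCc1ccccc1
Why: Williamson ether synthesis puts a benzyl group on the future C6 oxygen, where it stays until the final hydrogenolysis.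

**Step 2**
Reactants: 2 aryl bromide; 3 (E)-1-methoxy-3-(trimethylsilyloxy)buta-1,3-diene
Product: 6 naphthol 6-(benzyloxy)-5,7-dimethoxynaphthalen-2-ol, via aryne 4 (not isolated), via cycloadduct 5 (not isolated)
Conditions: lithium 2,2,6,6-tetramethylpiperidide (LiTMP, from TMPH and n-BuLi), THF, −78 °C to rt; then aqueous HCl, THF, rt
Reagents that add atoms: none
Why: Aryne Diels–Alder reaction, in which the amide base removes the hydrogen between bromine and methoxy of 2 and loss of LiBr gives aryne 4, whose more electrophilic carbon (remote from the flanking methoxy group) should bond to the nucleophilic CH2 terminus of diene 3, after which acid hydrolyses the silyl enol ether of 5 and eliminates methanol to aromatise ring B with the hydroxyl on C2.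

**Step 3**
Reactants: 6 naphthol
Product: 7 bromonaphthol 6-(benzyloxy)-1-bromo-5,7-dimethoxynaphthalen-2-ol
Conditions: NBS, CH2Cl2, −78 to 0 °C
Reagents that add atoms: N-bromosuccinimide, O=C1CCC(=O)N1Br
Why: Electrophilic bromination of a 2-naphthol should take place at C1, the alpha position ortho to the hydroxyl, which is far more reactive than any position of ring A at low temperature.

**Step 4**
Reactants: 8 4-bromo-3-methoxyphenol
Product: 9 aryl bromide 4-(benzyloxy)-1-bromo-2-methoxybenzene
Conditions: BnBr, K2CO3, DMF, 60 °C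
Reagents that add atoms: benzyl bromide, BrCc1ccccc1
Why: Williamson ether synthesis protects the future C4' hydroxyl of the C1 aryl ring as a benzyl ether.

**Step 5**
Reactants: 9 aryl bromide
Product: 10 boronate 2-[4-(benzyloxy)-2-methoxyphenyl]-4,4,5,5-tetramethyl-1,3,2-dioxaborolane
Conditions: B2pin2, PdCl2(dppf) (cat.), KOAc, 1,4-dioxane, 90 °C
Reagents that add atoms: bis(pinacolato)diboron, CC1(C)OB(OC1(C)C)B1OC(C)(C)C(C)(C)O1
Why: Miyaura borylation converts the electron-rich aryl bromide into the pinacol boronate without organolithium intermediates.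

**Step 6**
Reactants: 7 bromonaphthol; 10 boronate
Product: 11 biaryl naphthol 6-(benzyloxy)-1-[4-(benzyloxy)-2-methoxyphenyl]-5,7-dimethoxynaphthalen-2-ol
Conditions: Pd(OAc)2 (cat.), SPhos, K3PO4, toluene/H2O, 90 °C
Reagents that add atoms: none
Why: Suzuki–Miyaura coupling with a bulky dialkylbiarylphosphine should form the hindered C1–aryl bond, and the free naphthol is tolerated as its phenoxide.

**Step 7**
Reactants: 11 biaryl naphthol
Product: 12 carbamate 6-(benzyloxy)-1-[4-(benzyloxy)-2-methoxyphenyl]-5,7-dimethoxynaphthalen-2-yl N-isopropylcarbamate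
Conditions: i-PrNCO, Et3N (cat.), CH2Cl2, rt
Reagents that add atoms: isopropyl isocyanate, CC(C)N=C=O
Why: Base-catalysed addition of the naphthol to the isocyanate gives an N-isopropyl carbamate, a strong ortho-directing group that can be removed later under mild conditions.

**Step 8**
Reactants: 12 carbamate
Product: 16 silyl carbamate 6-(benzyloxy)-1-[4-(benzyloxy)-2-methoxyphenyl]-5,7-dimethoxy-3-(trimethylsilyl)naphthalen-2-yl N-isopropylcarbamate, via N-silyl carbamate 13 (not isolated), via C3-lithio carbamate 14 (not isolated), via N-silyl C3-silyl carbamate 15 (not isolated)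
Conditions: TBSOTf, TMEDA, Et2O, 0 °C to rt; n-BuLi, TMEDA, −78 °C; TMSCl, −78 °C to rt; aqueous NaHSO4
Reagents that add atoms: chlorotrimethylsilane, C[Si](C)(C)Cl
Why: Directed ortho-metalation, in which the carbamate (N-silylated in the flask) directs n-BuLi to C3, the only ortho position still bearing hydrogen, TMSCl traps the aryllithium and the N–Si bond is hydrolysed on work-up.

**Step 9**
Reactants: 16 silyl carbamate
Product: 18 silyl triflate 6-(benzyloxy)-1-[4-(benzyloxy)-2-methoxyphenyl]-5,7-dimethoxy-3-(trimethylsilyl)naphthalen-2-yl trifluoromethanesulfonate, via silyl naphthol 17 (not isolated)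
Conditions: DBU, Et2NH, MeCN, 40 °C; then PhNTf2, rt
Reagents that add atoms: N-phenylbis(trifluoromethanesulfonimide), O=S(=O)(N(c1ccccc1)S(=O)(=O)C(F)(F)F)C(F)(F)F
Why: The amidine base and Et2NH cleave the N–H carbamate by elimination to isopropyl isocyanate (trapped as the urea), and the liberated naphtholate 17 is sulfonylated by PhNTf2 to give the ortho-silylaryl triflate needed for fluoride-induced aryne formation.

**Step 10**
Reactants: 18 silyl triflate; 19 3,4-bis(benzyloxy)benzoic acid
Product: 21 hydroxy ketone [6-(benzyloxy)-1-[4-(benzyloxy)-2-methoxyphenyl]-3-hydroxy-5,7-dimethoxynaphthalen-2-yl][3,4-bis(benzyloxy)phenyl]methanone, via naphthalyne 20 (not isolated)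
Conditions: CsF, THF, 125 °C (sealed tube), 19 in excess
Reagents that add atoms: none
Why: Fluoride removes the silyl group of 18 and triflate leaves to give 2,3-naphthalyne 20; the caesium carboxylate of 19 adds through oxygen to C3, the C2 aryl anion so formed attacks the neighbouring ester carbonyl (4-exo-trig), and the four-membered alkoxide opens to the C3 naphtholate with the aroyl group on C2, so the C2–carbon and C3–oxygen bonds are made in one operation. The closest known reaction type is the insertion of arynes into the C–O bond of carboxylic acids to give ortho-hydroxyaryl ketones, applied here to a new aryne. No ring of the target is closed and no stereocentre is formed; the only ring made is the transient four-membered one. The step needs regioselectivity (oxygen to C3, not C2), which the aryl group on C1 should secure as the only substituent beside the triple bond (C4 bears hydrogen): it hinders in-plane approach to C2 and, as an sp2 carbon substituent, stabilises the negative charge building up on C2, the same bias that sends nucleophiles to the remote carbon of 3-arylbenzynes in the aryne synthesis of meta-terphenyls. The methoxy oxygen of the C1 aryl ring is too weak a donor to compete with the carboxylate (THF as solvent does not intercept such arynes either), and the excess of benzoate should keep the product naphtholate from capturing a second aryne.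

**Step 11**
Reactants: 21 hydroxy ketone
Product: 22 diarylmethane 6-(benzyloxy)-1-[4-(benzyloxy)-2-methoxyphenyl]-2-[3,4-bis(benzyloxy)benzyl]-5,7-dimethoxynaphthalen-3-ol
Conditions: Et3SiH, CF3CO2H, CH2Cl2, 0 °C to rt
Reagents that add atoms: none
Why: Ionic hydrogenation removes the carbonyl oxygen by protonation and two hydride transfers from Et3SiH through the doubly stabilised diarylmethyl cation, and cyclisation of this cation onto the C1 aryl ring is not expected because the only position in reach (C6') is meta to both of its alkoxy groups.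

**Step 12**
Reactants: 22 diarylmethane
Product: 23 target 1-(4-hydroxy-2-methoxyphenyl)-2-(3,4-dihydroxybenzyl)-5,7-dimethoxynaphthalene-3,6-diol (CNP0000244.0)
Conditions: H2 (1 atm), Pd on carbon, EtOAc/MeOH, rt
Reagents that add atoms: none
Why: Hydrogenolysis over palladium should cleave the four benzyl ethers to the pentaphenol, which is handled under inert gas because of the catechol.

**Compound list**

1 | 4-bromo-2,6-dimethoxyphenol | COc1cc(Br)cc(OC)c1O | starting material
2 | 2-(benzyloxy)-5-bromo-1,3-dimethoxybenzene | COc1cc(Br)cc(OC)c1OCc1ccccc1 | intermediate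
3 | (E)-1-methoxy-3-(trimethylsilyloxy)buta-1,3-diene | CO/C=C/C(=C)O[Si](C)(C)C | starting material
4 | 4-(benzyloxy)-3,5-dimethoxy-1,2-didehydrobenzene (aryne, formed in the flask) | C1#CC=C(OC)C(OCc2ccccc2)=C1OC | intermediate
5 | [6-(benzyloxy)-4,5,7-trimethoxy-1,4-dihydronaphthalen-2-yl]oxy-trimethylsilane (racemic at C4, formed in the flask) | COC1C=C(O[Si](C)(C)C)Cc2cc(OC)c(OCc3ccccc3)c(OC)c21 | intermediate
6 | 6-(benzyloxy)-5,7-dimethoxynaphthalen-2-ol | COc1cc2cc(O)ccc2c(OC)c1OCc1ccccc1 | intermediate
7 | 6-(benzyloxy)-1-bromo-5,7-dimethoxynaphthalen-2-ol | COc1cc2c(Br)c(O)ccc2c(OC)c1OCc1ccccc1 | intermediate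
8 | 4-bromo-3-methoxyphenol | COc1cc(O)ccc1Br | starting material
9 | 4-(benzyloxy)-1-bromo-2-methoxybenzene | COc1cc(OCc2ccccc2)ccc1Br | intermediate
10 | 2-[4-(benzyloxy)-2-methoxyphenyl]-4,4,5,5-tetramethyl-1,3,2-dioxaborolane | COc1cc(OCc2ccccc2)ccc1B1OC(C)(C)C(C)(C)O1 | intermediate
11 | 6-(benzyloxy)-1-[4-(benzyloxy)-2-methoxyphenyl]-5,7-dimethoxynaphthalen-2-ol | COc1cc(OCc2ccccc2)ccc1-c1c(O)ccc2c(OC)c(OCc3ccccc3)c(OC)cc12 | intermediate
12 | N-isopropylcarbamate of 11 | COc1cc(OCc2ccccc2)ccc1-c1c(OC(=O)NC(C)C)ccc2c(OC)c(OCc3ccccc3)c(OC)cc12 | intermediate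
13 | N-(tert-butyldimethylsilyl)-N-isopropylcarbamate of 11 (formed in the flask) | COc1cc(OCc2ccccc2)ccc1-c1c(OC(=O)N(C(C)C)[Si](C)(C)C(C)(C)C)ccc2c(OC)c(OCc3ccccc3)c(OC)cc12 | intermediate
14 | 3-lithio derivative of 13 (formed in the flask) | COc1cc(OCc2ccccc2)ccc1-c1c(OC(=O)N(C(C)C)[Si](C)(C)C(C)(C)C)c([Li])cc2c(OC)c(OCc3ccccc3)c(OC)cc12 | intermediate
15 | 3-(trimethylsilyl) derivative of 13 (formed in the flask) | COc1cc(OCc2ccccc2)ccc1-c1c(OC(=O)N(C(C)C)[Si](C)(C)C(C)(C)C)c([Si](C)(C)C)cc2c(OC)c(OCc3ccccc3)c(OC)cc12 | intermediate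
16 | 6-(benzyloxy)-1-[4-(benzyloxy)-2-methoxyphenyl]-5,7-dimethoxy-3-(trimethylsilyl)naphthalen-2-yl N-isopropylcarbamate | COc1cc(OCc2ccccc2)ccc1-c1c(OC(=O)NC(C)C)c([Si](C)(C)C)cc2c(OC)c(OCc3ccccc3)c(OC)cc12 | intermediate
17 | 6-(benzyloxy)-1-[4-(benzyloxy)-2-methoxyphenyl]-5,7-dimethoxy-3-(trimethylsilyl)naphthalen-2-ol (formed in the flask) | COc1cc(OCc2ccccc2)ccc1-c1c(O)c([Si](C)(C)C)cc2c(OC)c(OCc3ccccc3)c(OC)cc12 | intermediate
18 | 6-(benzyloxy)-1-[4-(benzyloxy)-2-methoxyphenyl]-5,7-dimethoxy-3-(trimethylsilyl)naphthalen-2-yl trifluoromethanesulfonate | COc1cc(OCc2ccccc2)ccc1-c1c(OS(=O)(=O)C(F)(F)F)c([Si](C)(C)C)cc2c(OC)c(OCc3ccccc3)c(OC)cc12 | intermediate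
19 | 3,4-bis(benzyloxy)benzoic acid | OC(=O)c1ccc(OCc2ccccc2)c(OCc2ccccc2)c1 | starting material
20 | 6-(benzyloxy)-1-[4-(benzyloxy)-2-methoxyphenyl]-5,7-dimethoxy-2,3-didehydronaphthalene (aryne, formed in the flask) | COc1cc(OCc2ccccc2)ccc1C1=C2C=C(OC)C(OCc3ccccc3)=C(OC)C2=CC#C1 | intermediate
21 | [6-(benzyloxy)-1-[4-(benzyloxy)-2-methoxyphenyl]-3-hydroxy-5,7-dimethoxynaphthalen-2-yl][3,4-bis(benzyloxy)phenyl]methanone | COc1cc(OCc2ccccc2)ccc1-c1c(C(=O)c2ccc(OCc3ccccc3)c(OCc3ccccc3)c2)c(O)cc2c(OC)c(OCc3ccccc3)c(OC)cc12 | intermediate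
22 | 6-(benzyloxy)-1-[4-(benzyloxy)-2-methoxyphenyl]-2-[3,4-bis(benzyloxy)benzyl]-5,7-dimethoxynaphthalen-3-ol | COc1cc(OCc2ccccc2)ccc1-c1c(Cc2ccc(OCc3ccccc3)c(OCc3ccccc3)c2)c(O)cc2c(OC)c(OCc3ccccc3)c(OC)cc12 | intermediate
23 | 1-(4-hydroxy-2-methoxyphenyl)-2-(3,4-dihydroxybenzyl)-5,7-dimethoxynaphthalene-3,6-diol | COc1cc(O)ccc1-c1c(Cc2ccc(O)c(O)c2)c(O)cc2c(OC)c(O)c(OC)cc12 | target

**Step count and risks**

Total: 12 steps; steps 4 and 5 form a two-step side branch. Longest linear sequence: 10 steps (1, 2, 3, 6, 7, 8, 9, 10, 11, 12).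

Most likely to fail, first: step 10. The C2 aryl anion, flanked by the C1 aryl ring, may be protonated before the 1,3-acyl shift, so that the addition stops at the C3 aryl ester, or the shift may be too slow for steric reasons. The fallback sets out from 18 and keeps the aryne but changes the bond-forming event. With CsF in N,N-dimethylformamide, aryne 20 should insert into the formamide C=O bond (oxygen to C3, formyl carbon to C2), and aqueous work-up would give the aldehyde 6-(benzyloxy)-1-[4-(benzyloxy)-2-methoxyphenyl]-3-hydroxy-5,7-dimethoxynaphthalene-2-carbaldehyde F1. An excess of 3,4-bis(benzyloxy)phenylmagnesium bromide F2 (from 1,2-bis(benzyloxy)-4-bromobenzene and magnesium in THF) would add to F1 to give the racemic carbinol [3,4-bis(benzyloxy)phenyl][6-(benzyloxy)-1-[4-(benzyloxy)-2-methoxyphenyl]-3-hydroxy-5,7-dimethoxynaphthalen-2-yl]methanol F3. Et3SiH and CF3CO2H would then reduce F3 to 22, where the route is rejoined.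

Second: step 2. The lithium amide or the liberated amine may add to aryne 4 in competition with the diene, or the cycloaddition may take both orientations. The fallback sets out from 2 and closes ring B by an acid-mediated Friedel–Crafts cyclisation, in which the symmetry of ring A makes the orientation unambiguous. Coupling of 2 with commercial (2-ethoxy-2-oxoethyl)zinc bromide (Pd(dba)2, P(t-Bu)3, THF) would give ethyl 2-[4-(benzyloxy)-3,5-dimethoxyphenyl]acetate F4. MeNH(OMe)·HCl with i-PrMgCl would convert it into 2-[4-(benzyloxy)-3,5-dimethoxyphenyl]-N-methoxy-N-methylacetamide F5. Commercial (1,3-dioxolan-2-ylmethyl)magnesium bromide would then give the keto acetal 1-[4-(benzyloxy)-3,5-dimethoxyphenyl]-3-(1,3-dioxolan-2-yl)propan-2-one F6. TsOH in warm toluene should close the acetal carbon onto the ring position ortho to the side chain (ortho and para to methoxy groups), and loss of ethylene glycol and enolisation would give 6, where the route is rejoined.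

Third: step 8. Metalation may occur on the C1 aryl ring at its C3'–H between the two alkoxy groups, or a benzyl ether may be deprotonated and undergo Wittig rearrangement. The fallback sets out from 6 and installs the silyl group before the C1 aryl ring is attached. Isopropyl isocyanate would give 6-(benzyloxy)-5,7-dimethoxynaphthalen-2-yl N-isopropylcarbamate F7. The sequence of step 8 would then give the 3-silyl carbamate 6-(benzyloxy)-5,7-dimethoxy-3-(trimethylsilyl)naphthalen-2-yl N-isopropylcarbamate F8, lithiation being expected at C3, away from the peri hydrogen. DBU and Et2NH would free 6-(benzyloxy)-5,7-dimethoxy-3-(trimethylsilyl)naphthalen-2-ol F9, and NBS would brominate C1 to give 6-(benzyloxy)-1-bromo-5,7-dimethoxy-3-(trimethylsilyl)naphthalen-2-ol F10. Coupling of F10 with 10 under the conditions of step 6 would give 17, which is triflated with PhNTf2 and DBU as in step 9.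

**Further compounds**

F1 | step 10 | 6-(benzyloxy)-1-[4-(benzyloxy)-2-methoxyphenyl]-3-hydroxy-5,7-dimethoxynaphthalene-2-carbaldehyde | COc1cc(OCc2ccccc2)ccc1-c1c(C=O)c(O)cc2c(OC)c(OCc3ccccc3)c(OC)cc12
F2 | step 10 | 3,4-bis(benzyloxy)phenylmagnesium bromide | Br[Mg]c1ccc(OCc2ccccc2)c(OCc2ccccc2)c1
F3 | step 10 | [3,4-bis(benzyloxy)phenyl][6-(benzyloxy)-1-[4-(benzyloxy)-2-methoxyphenyl]-3-hydroxy-5,7-dimethoxynaphthalen-2-yl]methanol (racemic) | COc1cc(OCc2ccccc2)ccc1-c1c(C(O)c2ccc(OCc3ccccc3)c(OCc3ccccc3)c2)c(O)cc2c(OC)c(OCc3ccccc3)c(OC)cc12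
F4 | step 2 | ethyl 2-[4-(benzyloxy)-3,5-dimethoxyphenyl]acetate | CCOC(=O)Cc1cc(OC)c(OCc2ccccc2)c(OC)c1
F5 | step 2 | 2-[4-(benzyloxy)-3,5-dimethoxyphenyl]-N-methoxy-N-methylacetamide | CON(C)C(=O)Cc1cc(OC)c(OCc2ccccc2)c(OC)c1
F6 | step 2 | 1-[4-(benzyloxy)-3,5-dimethoxyphenyl]-3-(1,3-dioxolan-2-yl)propan-2-one | COc1cc(CC(=O)CC2OCCO2)cc(OC)c1OCc1ccccc1
F7 | step 8 | 6-(benzyloxy)-5,7-dimethoxynaphthalen-2-yl N-isopropylcarbamate | COc1cc2cc(OC(=O)NC(C)C)ccc2c(OC)c1OCc1ccccc1
F8 | step 8 | 6-(benzyloxy)-5,7-dimethoxy-3-(trimethylsilyl)naphthalen-2-yl N-isopropylcarbamate | COc1cc2cc(OC(=O)NC(C)C)c([Si](C)(C)C)cc2c(OC)c1OCc1ccccc1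
F9 | step 8 | 6-(benzyloxy)-5,7-dimethoxy-3-(trimethylsilyl)naphthalen-2-ol | COc1cc2cc(O)c([Si](C)(C)C)cc2c(OC)c1OCc1ccccc1
F10 | step 8 | 6-(benzyloxy)-1-bromo-5,7-dimethoxy-3-(trimethylsilyl)naphthalen-2-ol | COc1cc2c(Br)c(O)c([Si](C)(C)C)cc2c(OC)c1OCc1ccccc1
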